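All runs were generated by integration with made-up constants, and the scatter is random.

A small charge of single-handed catalyst sits in a racemate and, with partner, turns each substrate into the product of its own hand.

| flask | left-handed substrate | right-handed substrate | partner | catalyst | remark | time |
|---|---|---|---|---|---|---|
| Saturday's | 0.085 M | 0.085 M | 1.5 equiv (in portions, 4) | 7 mol% | run made earlier; portions every 2.5 h |  |
| Tuesday's | 0.085 M | 0.085 M | 1.5 equiv (in portions, 4) | 20 mol% | run made earlier; portions every 2.5 h |  |
| Thursday's | 0.085 M | 0.085 M | 1.6 equiv (in portions, 4) | 15 mol% | run made earlier; portions every 2.5 h |  |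
| elm | 0.085 M | 0.085 M | 3.00 equiv | 5 mol% | everything together at the start | 40 h |
| birch | 0.085 M | 0.085 M | 1.50 equiv (in portions, 4) | 15 mol% | the portions of partner follow each other after 2.5 h, the first at the start | 40 h |

| run | time / h | left-handed product / % | right-handed product / % |
|---|---|---|---|
| Saturday's | 2.00 | 6 | 1 |
| Saturday's | 5.00 | 20 | 3 |
| Saturday's | 10.0 | 36 | 4 |
| Saturday's | 15.0 | 44 | 5 |
| Saturday's | 20.0 | 44 | 8 |
| Saturday's | 30.0 | 45 | 11 |
| Tuesday's | 2.50 | 17 | 0 |
| Tuesday's | 4.00 | 22 | 2 |
| Tuesday's | 6.00 | 30 | 3 |
| Tuesday's | 10.0 | 46 | 7 |
| Tuesday's | 15.0 | 48 | 9 |
| Tuesday's | 30.0 | 51 | 17 |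
| Thursday's | 6.00 | 28 | 0 |
| Thursday's | 12.0 | 45 | 9 |
| Thursday's | 15.0 | 47 | 12 |
| Thursday's | 25.0 | 49 | 9 |
| Thursday's | 30.0 | 52 | 17 |

(readings scatter by 2 percentage points)

- catalyst is single-handed; left-handed substrate and right-handed substrate are mirror images of each other, charged as a racemate, each of them at the stated concentration
- an excess is below zero if the other one leads

- the flask that ends with the higher excess of left-handed product over right-handed product, or "neither" when 2 percentage points or less lies between them (elm / birch / neither)
- excess of left-handed product over right-handed product at the end, elm
- excess of left-handed product over right-handed product at the end, birch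

We build the flask one step at a time, writing P and Q for the left-handed and right-handed products and taking the excess as (P−Q)/(P+Q). With the main step alone, P climbs towards half of the substrates charged and the excess stays at 100 %.

Now add the second step, the one to right-handed product. We assume both steps use the same catalyst and partner, so dividing one rate by the other, each per molecule of its own substrate, removes catalyst, partner and time. Saturday's readings at 10.0 h give 15.3, and Tuesday's at 6.00 h give 14.8; both are loose readings, with Q at 4 % and 3 % and a scatter of 2 percentage points. This is s, the selectivity factor: the logarithm of the fraction of left-handed substrate remaining, divided by the same logarithm for right-handed substrate. On this reckoning, recipes with these two substrates and this catalyst, at this one temperature, walk one curve of right-handed against left-handed substrate remaining. With 1.00 % of the left-handed substrate remaining, 74.0 % of the right-handed remains, and the excess is 58.3 %.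

Then add the rest: in Tuesday's run Q reads 9 % at 15.0 h and 17 % at 30.0 h, while P reads 48 % and 51 %. Thursday's readings at 30.0 h stand at 52 % and 17 %, an excess of 50.7 %, lower than the curve point. Birch is close to that recipe, with 1.50 equiv of partner against 1.6 equiv, though it is read later, at 40 h; we commit to about that figure for it. Elm holds 3.00 equiv of partner, more than birch's 1.50 equiv, but 5 mol% of catalyst, less than birch's 15 mol%; our judgement, without a number, places elm further along the curve and lower.

The forecast says birch, with 28 % for elm and 41 % for birch, lower than our figure; it reads the late growth as “mainly like an uncatalysed, non-selective background reaction driven by partner”.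

The simulation gives birch: elm 35.0 %, birch 53.2 %.

    partner + catalyst + left-handed substrate → catalyst + left-handed product (k = 510 M⁻² h⁻¹)
    partner + catalyst + right-handed substrate → catalyst + right-handed product (k = 36.0 M⁻² h⁻¹)
    catalyst ⇌ dormant form (K = 0.910, k = 0.0290 h⁻¹)

Birch at 40.0 h keeps 0.59 % of its left-handed substrate, so s gives 71.5 % of the right-handed substrate remaining, and the flask holds 70 %. The neighbouring flask is birch with 0.600 equiv of partner. At 40.0 h it has 0.061 % of its partner and 45 % of its left-handed substrate left. From that, s gives 2.52 % of right-handed product; the flask holds 2.71 %, and its excess is 81.9 %.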